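The ring carbons are labelled from the vinylic CH (C1) to the vinylic carbon holding CO2H carbon C14 (C10); C4 has methyl C15, C6 and C8 the acetates, C7 the isopropyl unit C11–C13. The plan cuts C6–C7. It exploits the O6–C6–C7–C11 array of the ten-membered ring: a secondary alcohol next to C4=C5 whose neighbour can carry isopropenyl is the homoallylic alcohol left by a [2,3]-Wittig shift. One operation contracts a 13-membered C6–O–C12 bis-allylic ether to the carbocycle, making C6–C7 and two stereocentres under the influence of C8. The precursor is that cyclic ether: Z olefins at C4=C5 and C7=C11, E at C1=C10, O8 and O14 silylated.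

Key step: step 15

Remark: the ring locants C1–C15 are also used for the open-chain intermediates; 3 and 4 (one carbinol centre) and 8 and 9 (the phosphorus-bearing carbon) are stereoisomer mixtures at centres that the following step removes.

Step 1
Reactants: 1 nerol
Product: 2 neryl 4-methoxybenzyl (PMB) ether
Conditions: NaH, 4-MeOC6H4CH2Cl, n-Bu4NI (cat.), THF–DMF, 0 °C → rt
Reagents that add atoms: 4-methoxybenzyl chloride, COc1ccc(CCl)cc1
Why: Williamson etherification of the primary allylic alkoxide with a benzylic chloride; the ether tolerates the hydride, base and silylation steps ahead and is removable oxidatively in step 13 without touching silyl ethers.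

Step 2
Reactants: 2 neryl PMB ether
Product: 3 racemic 6,7-epoxide of 2
Conditions: mCPBA (1.0 equiv), NaHCO3, CH2Cl2, −20 → 0 °C
Reagents that add atoms: 3-chloroperoxybenzoic acid, OOC(=O)c1cccc(Cl)c1
Why: Prilezhaev epoxidation: the isopropylidene olefin is the more electron-rich of the two trisubstituted olefins because the other is deactivated by the allylic ether oxygen, so one equivalent of peracid at low temperature should react mainly at the chain end; the new centre is racemic and is excised in step 3.

Step 3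
Reactants: 3 racemic epoxide
Product: 5 (4Z)-6-(4-methoxybenzyloxy)-4-methylhex-4-enal (C1–C6 with C15), via vicinal diol 4 (not isolated)
Conditions: H5IO6, THF–Et2O, 0 °C
Reagents that add atoms: none
Why: Acid-mediated epoxide hydrolysis and Malaprade glycol cleavage in one flask release acetone and leave the C1 aldehyde (its oxygen is the former epoxide oxygen, water having entered at the tertiary carbon), while the PMB ether and the Z olefin are inert to periodic acid at 0 °C.

Step 4
Reactants: 6 (R)-trityl glycidyl ether; 7 triethyl phosphonoacetate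
Product: 9 diethyl {(5R)-2-oxo-5-[(trityloxy)methyl]oxolan-3-yl}phosphonate, via ring-opened sodium alkoxide 8 (not isolated)
Conditions: NaH, DME, 0 °C; then 6, reflux; aqueous work-up
Reagents that add atoms: none
Why: The sodium phosphonoacetate carbanion opens the epoxide by SN2 attack at its unsubstituted carbon and the alkoxide so formed lactonises onto the ethyl ester (5-exo-trig acyl substitution), so the future C8 centre is never a reaction site and keeps the glycidyl configuration.

Step 5
Reactants: 9 phosphono lactone; 5 aldehyde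
Product: 10 (3E,5R)-3-[(4Z)-6-(4-methoxybenzyloxy)-4-methylhex-4-en-1-ylidene]-5-[(trityloxy)methyl]oxolan-2-one
Conditions: NaH, THF, 0 °C → rt
Reagents that add atoms: none
Why: Horner–Wadsworth–Emmons olefination; α-phosphono-γ-butyrolactones deliver mainly the E-alkylidene lactone, in which the chain lies anti to the carbonyl, which is the C1=C10 geometry of the target, and any Z isomer is removed by chromatography.

Step 6
Reactants: 10 alkylidene lactone
Product: 11 (2R,4E,8Z)-4-(hydroxymethyl)-10-(4-methoxybenzyloxy)-8-methyl-1-(trityloxy)deca-4,8-dien-2-ol (C14 and C8 hydroxyls free)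
Conditions: i-Bu2AlH (4 equiv), CH2Cl2, −78 → 0 °C; aq. KNaC4H4O6 (tartrate)
Reagents that add atoms: none
Why: 1,2-Reduction of the conjugated lactone by i-Bu2AlH through the lactol gives the C14 allylic alcohol and the C8 carbinol without conjugate reduction or change of olefin geometry; both ethers are inert.

Step 7
Reactants: 11 diol
Product: 13 C8 TBS, C14 TBDPS bis-silyl ether, via C14 mono-TBDPS ether 12 (not isolated)
Conditions: t-BuPh2SiCl, imidazole, DMF, 0 °C; then t-BuMe2SiCl, imidazole, DMAP (cat.), 40 °C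
Reagents that add atoms: tert-butyl(chloro)diphenylsilane, CC(C)(C)[Si](Cl)(c1ccccc1)c1ccccc1; tert-butyl(chloro)dimethylsilane, CC(C)(C)[Si](C)(C)Cl
Why: Sequential silylation with chlorosilane and imidazole: the bulky diphenyl reagent reacts only with the primary allylic hydroxyl at 0 °C and the smaller reagent then caps the secondary C8 hydroxyl, giving the acid-stability gradient (O14 more robust than O8) that the endgame uses.

Step 8
Reactants: 13 bis-silyl trityl ether
Product: 14 C7 primary alcohol
Conditions: TsOH·H2O (0.1 equiv), MeOH–CH2Cl2, 0 °C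
Reagents that add atoms: none
Why: Acid-catalysed methanolysis of the trityl ether proceeds through the stabilised trityl cation (SN1) and is much faster than cleavage of a hindered secondary TBS ether, a TBDPS ether or an allylic PMB ether at 0 °C.

Step 9
Reactants: 14 primary alcohol
Product: 15 C7 aldehyde (α-silyloxy aldehyde)
Conditions: Dess–Martin periodinane, NaHCO3, CH2Cl2, 0 °C → rt
Reagents that add atoms: none
Why: Dess–Martin oxidation under buffered, non-basic conditions gives the α-silyloxy aldehyde without epimerising C8; it is used without storage.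

Step 10
Reactants: 15 aldehyde; 16 ethyl 2-[bis(2,2,2-trifluoroethoxy)phosphoryl]propanoate
Product: 17 ethyl (2Z,4R,6E,10Z)-trienoate (C7=C11 Z, C12 ester)
Conditions: KN(SiMe3)2, 18-crown-6, THF, −78 °C
Reagents that add atoms: none
Why: Still–Gennari olefination: the electron-poor trifluoroethyl phosphonate with a crown-sequestered potassium counter-ion eliminates under kinetic control to the Z-trisubstituted enoate, so C12 ends cis to C8 across C7=C11, the geometry that the ring contraction translates into the C6/C7 relationship.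

Step 11
Reactants: 17 Z-enoate
Product: 18 C12 Z-allylic alcohol
Conditions: i-Bu2AlH, CH2Cl2, −78 °C; aq. KNaC4H4O6 (tartrate)
Reagents that add atoms: none
Why: 1,2-Reduction of the enoate by i-Bu2AlH at low temperature gives the Z-allylic alcohol with no effect on ethers or olefins.

Step 12
Reactants: 18 allylic alcohol
Product: 20 C12 allylic chloride, via allylic mesylate 19 (not isolated)
Conditions: MeSO2Cl, 2,4,6-collidine, LiCl, DMF, 0 °C
Reagents that add atoms: lithium chloride, [Li+].[Cl-]
Why: Mesylation followed by SN2 displacement with chloride in DMF turns the primary allylic alcohol into the chloride without allylic transposition or loss of the Z geometry; collidine buffers the acid so that silyl and PMB ethers survive.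

Step 13
Reactants: 20 PMB ether chloride
Product: 21 C6 alcohol, C12 chloride (hydroxy chloride)
Conditions: DDQ, CH2Cl2–pH 7 buffer, 0 °C
Reagents that add atoms: none
Why: Oxidative PMB cleavage (hydride abstraction by DDQ, hydrolysis of the resulting oxocarbenium ion) frees O6 under buffered conditions to which the allylic chloride, the silyl ethers and the unconjugated olefins are inert.

Step 14
Reactants: 21 hydroxy chloride
Product: 22 13-membered bis-allylic ether, (3Z,7E,10R,11Z)-10-(tert-butyldimethylsilyloxy)-8-[(tert-butyldiphenylsilyloxy)methyl]-4,12-dimethyl-1-oxacyclotrideca-3,7,11-triene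
Conditions: NaH, n-Bu4NI (cat.), THF, reflux, syringe-pump addition to 0.002 M
Reagents that add atoms: none
Why: Intramolecular Williamson etherification under high dilution: an unhindered primary alkoxide displaces a primary allylic halide (iodide formed in situ), and the two Z olefins bend the chain so that the ends can meet; slow addition keeps oligomers down.

Step 15
Reactants: 22 13-membered ether
Product: 24 ten-membered 6-hydroxy-7-isopropenyl carbocycle (C8 OTBS, C14 OTBDPS), via C6-lithiated cyclic ether 23 (not isolated)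
Conditions: n-BuLi (2 equiv), THF, −78 → −20 °C; H2O quench
Reagents that add atoms: none
Why: n-BuLi removes one C6 proton to give an oxygen-bearing allyl anion (C6–C5–C4) whose C6 terminus adds to C7 across the five-centre array C6–O–C12–C11–C7, the double bond moving to C11=C12 as the C12–O bond is cut; quench of the lithium alkoxide gives 24. This is a [2,3]-Wittig rearrangement used as a ring contraction, a known reaction of 13-membered bis-allylic ethers that gives ten-membered germacrane-type carbocycles. The ten-membered ring closes by bonding of C6 to C7 with the reacting olefin left outside the new ring (exo mode, 10-exo-trig in sense), both reacting carbons being already tied together in the 13-membered ring. C6 and C7 are set together: because C12 and C8 are cis on C7=C11 and the C5 arm sits exo on the envelope, O6 and C8 become syn across the new bond, and the C8 centre chooses the face of C7, since allylic 1,3-strain of the Z olefin keeps H8 in the olefin plane and C6 then bonds anti to the bulky silyloxy group. The step needs lithiation at C6 and not at C12 or at the C14 methylene: C6 is flanked only by the C5 vinylic CH, whereas C12 is hemmed in by the C11 methyl and the cis C8 branch, the C14 methylene by its diphenylsilyl group, no silyl ether can chelate lithium toward C12, and a C12 anion would have to attack the fully substituted C4. C4=C5 and C1=C10 take no part and are carried through unchanged.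

Step 16
Reactants: 24 isopropenyl alcohol
Product: 25 7-isopropyl alcohol
Conditions: H2 (1 atm), RhCl(PPh3)3 (10 mol %), toluene–EtOH, rt
Reagents that add atoms: none
Why: Homogeneous hydrogenation with RhCl(PPh3)3 is strongly sensitive to olefin substitution, so the 1,1-disubstituted isopropenyl group is saturated while the two trisubstituted ring olefins remain; no stereocentre is created.

Step 17
Reactants: 25 C8 TBS ether
Product: 26 6,8-diol (C14 OTBDPS)
Conditions: 48% aq. HF, MeCN, 0 °C
Reagents that add atoms: none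
Why: Protodesilylation with aqueous HF in acetonitrile cleaves the trialkylsilyl ether at O8 far faster than the acid-stable diphenylsilyl ether at O14, giving the 6,8-diol.

Step 18
Reactants: 26 diol
Product: 27 6,8-diacetate (C14 OTBDPS)
Conditions: Ac2O, pyridine, DMAP (cat.), CH2Cl2, rt
Reagents that add atoms: acetic anhydride, CC(=O)OC(C)=O
Why: DMAP-catalysed acylation esterifies both hindered secondary hydroxyls; putting the C8 acetate on before C14 is oxidised prevents lactol and lactone formation between O8 and C14.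

Step 19
Reactants: 27 diacetate silyl ether
Product: 28 C14 allylic alcohol
Conditions: HF·pyridine, pyridine, THF, 0 °C → rt
Reagents that add atoms: none
Why: Fluoride-mediated desilylation under pyridine-buffered conditions frees the primary allylic alcohol without the acetyl migration or hydrolysis that a basic fluoride source could cause.

Step 20
Reactants: 28 allylic alcohol
Product: 29 C14 enal
Conditions: MnO2, CH2Cl2, rt
Reagents that add atoms: none
Why: MnO2 oxidises allylic alcohols selectively on its surface and stops at the aldehyde, giving the E enal with the C1=C10 geometry intact.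

Step 21
Reactants: 29 enal
Product: 30 CNP0172943.1 (target acid)
Conditions: NaClO2, NaH2PO4, 2-methyl-2-butene, t-BuOH–H2O, 0 °C → rt
Reagents that add atoms: sodium chlorite, [Na+].[O-]Cl=O
Why: Pinnick (chlorite) oxidation converts the enal into the carboxylic acid; 2-methyl-2-butene traps hypochlorous acid so that the ring olefins, the allylic acetate and the stereocentres are untouched.

Compound list

1 | nerol, (2Z)-3,7-dimethylocta-2,6-dien-1-ol | OC/C=C(/C)CCC=C(C)C | starting material
2 | neryl 4-methoxybenzyl ether, 1-{[(2Z)-3,7-dimethylocta-2,6-dien-1-yl]oxymethyl}-4-methoxybenzene | COc1ccc(COC/C=C(/C)CCC=C(C)C)cc1 | intermediate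
3 | 3-[(3Z)-5-(4-methoxybenzyloxy)-3-methylpent-3-en-1-yl]-2,2-dimethyloxirane (racemic) | COc1ccc(COC/C=C(/C)CCC2OC2(C)C)cc1 | intermediate
4 | (6Z)-8-(4-methoxybenzyloxy)-2,6-dimethyloct-6-ene-2,3-diol (racemic, not isolated) | COc1ccc(COC/C=C(/C)CCC(O)C(C)(C)O)cc1 | intermediate
5 | (4Z)-6-(4-methoxybenzyloxy)-4-methylhex-4-enal | COc1ccc(COC/C=C(/C)CCC=O)cc1 | intermediate
6 | (R)-trityl glycidyl ether, (2R)-2-[(triphenylmethoxy)methyl]oxirane | C1[C@@H](O1)COC(c2ccccc2)(c3ccccc3)c4ccccc4 | starting material
7 | triethyl phosphonoacetate | CCOC(=O)CP(=O)(OCC)OCC | starting material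
8 | sodium alkoxide of ethyl (4R)-2-(diethoxyphosphoryl)-4-hydroxy-5-(trityloxy)pentanoate (C2 epimers, not isolated) | CCOC(=O)C(C[C@@H]([O-])COC(c1ccccc1)(c2ccccc2)c3ccccc3)P(=O)(OCC)OCC.[Na+] | intermediate
9 | diethyl {(5R)-2-oxo-5-[(trityloxy)methyl]oxolan-3-yl}phosphonate (C3 epimers) | C1[C@@H](OC(=O)C1P(=O)(OCC)OCC)COC(c2ccccc2)(c3ccccc3)c4ccccc4 | intermediate
10 | (3E,5R)-3-[(4Z)-6-(4-methoxybenzyloxy)-4-methylhex-4-en-1-ylidene]-5-[(trityloxy)methyl]oxolan-2-one | COc1ccc(COC/C=C(/C)CC/C=C2\C[C@H](COC(c3ccccc3)(c4ccccc4)c5ccccc5)OC2=O)cc1 | intermediate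
11 | (2R,4E,8Z)-4-(hydroxymethyl)-10-(4-methoxybenzyloxy)-8-methyl-1-(trityloxy)deca-4,8-dien-2-ol | COc1ccc(COC/C=C(/C)CC/C=C(/CO)C[C@@H](O)COC(c2ccccc2)(c3ccccc3)c4ccccc4)cc1 | intermediate
12 | (2R,4E,8Z)-4-[(tert-butyldiphenylsilyloxy)methyl]-10-(4-methoxybenzyloxy)-8-methyl-1-(trityloxy)deca-4,8-dien-2-ol (not isolated) | COc1ccc(COC/C=C(/C)CC/C=C(/CO[Si](c2ccccc2)(c3ccccc3)C(C)(C)C)C[C@@H](O)COC(c4ccccc4)(c5ccccc5)c6ccccc6)cc1 | intermediate
13 | (2R,4E,8Z)-2-(tert-butyldimethylsilyloxy)-4-[(tert-butyldiphenylsilyloxy)methyl]-10-(4-methoxybenzyloxy)-8-methyl-1-(trityloxy)deca-4,8-diene | COc1ccc(COC/C=C(/C)CC/C=C(/CO[Si](c2ccccc2)(c3ccccc3)C(C)(C)C)C[C@@H](O[Si](C)(C)C(C)(C)C)COC(c4ccccc4)(c5ccccc5)c6ccccc6)cc1 | intermediate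
14 | (2R,4E,8Z)-2-(tert-butyldimethylsilyloxy)-4-[(tert-butyldiphenylsilyloxy)methyl]-10-(4-methoxybenzyloxy)-8-methyldeca-4,8-dien-1-ol | COc1ccc(COC/C=C(/C)CC/C=C(/CO[Si](c2ccccc2)(c3ccccc3)C(C)(C)C)C[C@@H](O[Si](C)(C)C(C)(C)C)CO)cc1 | intermediate
15 | (2R,4E,8Z)-2-(tert-butyldimethylsilyloxy)-4-[(tert-butyldiphenylsilyloxy)methyl]-10-(4-methoxybenzyloxy)-8-methyldeca-4,8-dienal | COc1ccc(COC/C=C(/C)CC/C=C(/CO[Si](c2ccccc2)(c3ccccc3)C(C)(C)C)C[C@@H](O[Si](C)(C)C(C)(C)C)C=O)cc1 | intermediate
16 | ethyl 2-[bis(2,2,2-trifluoroethoxy)phosphoryl]propanoate | CCOC(=O)C(C)P(=O)(OCC(F)(F)F)OCC(F)(F)F | starting material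
17 | ethyl (2Z,4R,6E,10Z)-4-(tert-butyldimethylsilyloxy)-6-[(tert-butyldiphenylsilyloxy)methyl]-12-(4-methoxybenzyloxy)-2,10-dimethyldodeca-2,6,10-trienoate | COc1ccc(COC/C=C(/C)CC/C=C(/CO[Si](c2ccccc2)(c3ccccc3)C(C)(C)C)C[C@@H](O[Si](C)(C)C(C)(C)C)/C=C(/C)C(=O)OCC)cc1 | intermediate
18 | (2Z,4R,6E,10Z)-4-(tert-butyldimethylsilyloxy)-6-[(tert-butyldiphenylsilyloxy)methyl]-12-(4-methoxybenzyloxy)-2,10-dimethyldodeca-2,6,10-trien-1-ol | COc1ccc(COC/C=C(/C)CC/C=C(/CO[Si](c2ccccc2)(c3ccccc3)C(C)(C)C)C[C@@H](O[Si](C)(C)C(C)(C)C)/C=C(/C)CO)cc1 | intermediate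
19 | methanesulfonate of 18 at O12 (not isolated) | COc1ccc(COC/C=C(/C)CC/C=C(/CO[Si](c2ccccc2)(c3ccccc3)C(C)(C)C)C[C@@H](O[Si](C)(C)C(C)(C)C)/C=C(/C)COS(C)(=O)=O)cc1 | intermediate
20 | (2Z,4R,6E,10Z)-1-chloro-4-(tert-butyldimethylsilyloxy)-6-[(tert-butyldiphenylsilyloxy)methyl]-12-(4-methoxybenzyloxy)-2,10-dimethyldodeca-2,6,10-triene | COc1ccc(COC/C=C(/C)CC/C=C(/CO[Si](c2ccccc2)(c3ccccc3)C(C)(C)C)C[C@@H](O[Si](C)(C)C(C)(C)C)/C=C(/C)CCl)cc1 | intermediate
21 | (2Z,6E,9R,10Z)-12-chloro-9-(tert-butyldimethylsilyloxy)-7-[(tert-butyldiphenylsilyloxy)methyl]-3,11-dimethyldodeca-2,6,10-trien-1-ol | OC/C=C(/C)CC/C=C(/CO[Si](c1ccccc1)(c2ccccc2)C(C)(C)C)C[C@@H](O[Si](C)(C)C(C)(C)C)/C=C(/C)CCl | intermediate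
22 | (3Z,7E,10R,11Z)-10-(tert-butyldimethylsilyloxy)-8-[(tert-butyldiphenylsilyloxy)methyl]-4,12-dimethyl-1-oxacyclotrideca-3,7,11-triene (ring O between C6 and C12) | O1C/C=C(/C)CC/C=C(/CO[Si](c2ccccc2)(c3ccccc3)C(C)(C)C)C[C@@H](O[Si](C)(C)C(C)(C)C)/C=C(/C)C1 | intermediate
23 | 22 lithiated at C6, the ring carbon between O and C5 (not isolated) | [Li]C1/C=C(/C)CC/C=C(/CO[Si](c2ccccc2)(c3ccccc3)C(C)(C)C)C[C@@H](O[Si](C)(C)C(C)(C)C)/C=C(/C)CO1 | intermediate
24 | ring-numbered cyclodeca-1(10),4-diene: 6-hydroxy, 7-isopropenyl, 8-OTBS, 4-methyl, 10-(TBDPSOCH2); 4Z, 1(10)E; 6-OH and 7-isopropenyl cis, 8-OTBS trans to both; C8 R | O[C@@H]1/C=C(/C)CC/C=C(/CO[Si](c2ccccc2)(c3ccccc3)C(C)(C)C)C[C@@H](O[Si](C)(C)C(C)(C)C)[C@@H]1C(C)=C | intermediate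
25 | as 24 with 7-isopropyl | O[C@@H]1/C=C(/C)CC/C=C(/CO[Si](c2ccccc2)(c3ccccc3)C(C)(C)C)C[C@@H](O[Si](C)(C)C(C)(C)C)[C@@H]1C(C)C | intermediate
26 | 6,8-dihydroxy-7-isopropyl-4-methyl-10-(TBDPSOCH2)cyclodeca-1(10),4-diene, configuration as 24 | O[C@@H]1/C=C(/C)CC/C=C(/CO[Si](c2ccccc2)(c3ccccc3)C(C)(C)C)C[C@@H](O)[C@@H]1C(C)C | intermediate
27 | 6,8-diacetate of 26 | CC(=O)O[C@@H]1/C=C(/C)CC/C=C(/CO[Si](c2ccccc2)(c3ccccc3)C(C)(C)C)C[C@@H](OC(C)=O)[C@@H]1C(C)C | intermediate
28 | 6,8-diacetoxy-10-(hydroxymethyl)-7-isopropyl-4-methylcyclodeca-1(10),4-diene | CC(=O)O[C@@H]1/C=C(/C)CC/C=C(/CO)C[C@@H](OC(C)=O)[C@@H]1C(C)C | intermediate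
29 | 6,8-diacetoxy-7-isopropyl-4-methylcyclodeca-1(10),4-diene-10-carbaldehyde | CC(=O)O[C@@H]1/C=C(/C)CC/C=C(/C=O)C[C@@H](OC(C)=O)[C@@H]1C(C)C | intermediate
30 | CNP0172943.1: (6R,7S,8R)-6,8-diacetoxy-7-isopropyl-4-methylcyclodeca-1(10),4-diene-10-carboxylic acid (ring numbering as above; 4Z, 1(10)E) | CC(=O)O[C@@H]1/C=C(/C)CC/C=C(/C(=O)O)C[C@@H](OC(C)=O)[C@@H]1C(C)C | target

Total steps: 21. Longest linear sequence: 20 (nerol 1 to 30; step 4 lies on the short branch).

Steps most likely to fail

Step 15. Lithiation could occur at the other ether methylene or at the silyloxy methylene, bonding could take the wrong face of C7, or a [1,2]-shift could compete. The fallback sets out from 21 and returns at 24, and it fixes the nucleophilic carbon by a tin substituent instead of by deprotonation. Bu3SnLi (2.2 equiv, THF, −78 °C; the first equivalent only deprotonates the hydroxyl) displaces the chloride of 21 to give the C6 hydroxy C12 allylstannane F1. MnO2 in CH2Cl2 oxidises the C6 alcohol to the Z enal, stannyl enal F2. BF3·OEt2 in CH2Cl2 at −78 °C under high dilution then promotes intramolecular SE2' addition of the allylstannane to the aldehyde, a known type of Lewis-acid macrocyclisation. It forms the same C6–C7 bond with the olefin shifted to C11=C12. Its open antiperiplanar transition state is syn-selective for O6 and C8, as 24 requires.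

Step 14. Intermolecular etherification could outrun closure of the 13-membered ring, and the base could eliminate HCl from the hindered C12 chloride. The fallback sets out from 17 and returns at 22, moving the leaving group to the unhindered C6 terminus so that the C12 alkoxide is the nucleophile. DDQ (buffered CH2Cl2) removes the PMB group of 17 to give the C6 hydroxy enoate F3. MeSO2Cl/collidine/LiCl in DMF converts it through the allylic mesylate F4 (not isolated) into the C6 chloro enoate F5. i-Bu2AlH at −78 °C reduces the ester to the C6 chloro C12 alcohol F6. NaH in THF under high dilution then closes the ring by SN2 displacement at the primary neryl-type chloride, giving 22.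

Step 17. The primary allylic silyl ether could be lost together with the C8 silyl ether, or the acid could ionise the C6 allylic alcohol. The fallback sets out from 25 and returns at 26 by redistributing the protecting groups without acid. n-Bu4NF in THF removes both silyl groups to give the 6,8,14-triol F7. t-BuPh2SiCl/imidazole in DMF at 0 °C then silylates only the primary C14 hydroxyl, which is 26.

Further compounds

F1 | step 15 | C6 hydroxy C12 tributylstannane (open chain, C8 OTBS, C14 OTBDPS) | OC/C=C(/C)CC/C=C(/CO[Si](c1ccccc1)(c2ccccc2)C(C)(C)C)C[C@@H](O[Si](C)(C)C(C)(C)C)/C=C(/C)C[Sn](CCCC)(CCCC)CCCC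
F2 | step 15 | C6 (Z)-enal C12 tributylstannane | O=C/C=C(/C)CC/C=C(/CO[Si](c1ccccc1)(c2ccccc2)C(C)(C)C)C[C@@H](O[Si](C)(C)C(C)(C)C)/C=C(/C)C[Sn](CCCC)(CCCC)CCCC
F3 | step 14 | C6 hydroxy C12 ethyl ester (17 without PMB) | OC/C=C(/C)CC/C=C(/CO[Si](c1ccccc1)(c2ccccc2)C(C)(C)C)C[C@@H](O[Si](C)(C)C(C)(C)C)/C=C(/C)C(=O)OCC
F4 | step 14 | C6 methanesulfonate of F3 (not isolated) | CS(=O)(=O)OC/C=C(/C)CC/C=C(/CO[Si](c1ccccc1)(c2ccccc2)C(C)(C)C)C[C@@H](O[Si](C)(C)C(C)(C)C)/C=C(/C)C(=O)OCC
F5 | step 14 | C6 chloro C12 ethyl ester | ClC/C=C(/C)CC/C=C(/CO[Si](c1ccccc1)(c2ccccc2)C(C)(C)C)C[C@@H](O[Si](C)(C)C(C)(C)C)/C=C(/C)C(=O)OCC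
F6 | step 14 | C6 chloro C12 alcohol | ClC/C=C(/C)CC/C=C(/CO[Si](c1ccccc1)(c2ccccc2)C(C)(C)C)C[C@@H](O[Si](C)(C)C(C)(C)C)/C=C(/C)CO
F7 | step 17 | 6,8-dihydroxy-10-(hydroxymethyl)-7-isopropyl-4-methylcyclodeca-1(10),4-diene | O[C@@H]1/C=C(/C)CC/C=C(/CO)C[C@@H](O)[C@@H]1C(C)C
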